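## Retrosynthetic overview

- Target 23 is a 6,8-diformyl-5,7-dihydroxychroman (pyran ring O1–C2–C3–C4–C4a–C8a) whose C2 is also C2' of a 3,3-dimethylnorbornane, with O1 endo, C3 exo and the C4 isobutyl group cis to C3'. The strategy rests on one feature: spiro C2 and benzylic C4 are 1,5-related through O1, C8a and C4a, so the hydrogen on C4 can be the former exo hydrogen of C2' in a secondary endo-norbornyl aryl ether, and its departure lets C3 bond to C2.
- Disconnections, backwards: O-methyl groups and the C6/C8 formyl groups from 23; the C3 formyl group from 19 (decarbonylation); C4–H and C2–C3 from 18 (1,5-hydride shift and ring closure of enal 16); enal 16 from ketone 12 (olefination, reduction, oxidation); ketone 12 from nitrile 9 (isobutyllithium); aryl ether 9 from endo-camphenilol 4 and fluoronitrile 7 (SNAr).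
- Ring order: the norbornane comes intact from (−)-camphene 1 and the arene from 1-fluoro-3,5-dimethoxybenzene 5. The pyran ring is the only ring made (step 9), and the quaternary spiro centre arises there from a C–H stereocentre.
- Two design choices: the ether is made on the non-enolisable nitrile, because an alkoxide would only enolise the aryl isobutyl ketone; the phenols are carried as methyl ethers, because their C–H bonds are poor hydride donors and do not compete in step 9.

Key step: step 9

Assumption: (−)-camphene of high enantiomeric purity is used (commercial material upgraded if needed, for example by crystallising 4 or an ester of it); the optical purity of 23 follows from it. Chroman numbering is used throughout and norbornane atoms are primed (C2 = C2').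

## Route

Step 1
Reactants: 1 (1S,4R)-(−)-camphene
Product: 3 (1R,4S)-camphenilone, via camphene ozonide 2 (not isolated)
Conditions: O3, CH2Cl2, −78 °C; then Me2S, −78 °C → rt
Reagents that add atoms: ozone, [O-][O+]=O
Why: Ozonolysis with reductive work-up cleaves the exocyclic C=CH2 bond to the ketone, and the bridgehead stereocentres are untouched because the bridgehead alpha-carbon cannot enolise.

Step 2
Reactants: 3 (1R,4S)-camphenilone
Product: 4 endo-camphenilol [(1R,2R,4S)-3,3-dimethylbicyclo[2.2.1]heptan-2-ol; OH endo; C2–H exo]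
Conditions: LiAlH4, Et2O, 0 °C → rt; then H2O, aq. NaOH
Reagents that add atoms: none
Why: Hydride addition to the norbornanone should occur from the exo face (the endo face is shielded by the endo hydrogens on C5/C6 and the endo methyl on C3), which sets C2 with OH endo and H exo; the minor exo alcohol is removed by chromatography or crystallisation.

Step 3
Reactants: 5 1-fluoro-3,5-dimethoxybenzene
Product: 7 2-fluoro-4,6-dimethoxybenzonitrile, via N-chlorosulfonyl amide 6 (not isolated)
Conditions: ClSO2NCO, CH2Cl2, 0 °C → rt; then DMF, 0 °C → rt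
Reagents that add atoms: chlorosulfonyl isocyanate, O=C=NS(=O)(=O)Cl
Why: Electrophilic aromatic amidation with chlorosulfonyl isocyanate followed by DMF-induced loss of chlorosulfonic acid (one-pot arene cyanation) should occur at C2, para to one methoxy group and ortho to the other, because the alternative doubly activated site lies between both methoxy groups and is more hindered; the minor regioisomer is removed by crystallisation.

Step 4
Reactants: 4 endo-camphenilol; 7 2-fluoro-4,6-dimethoxybenzonitrile
Product: 9 2-{[(1R,2R,4S)-3,3-dimethylbicyclo[2.2.1]heptan-2-yl]oxy}-4,6-dimethoxybenzonitrile, via sodium alkoxide 8 (not isolated)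
Conditions: NaH, THF, 0 → 50 °C; then 7, DMF, rt → 60 °C
Reagents that add atoms: none
Why: Nucleophilic aromatic substitution (addition–elimination) of fluoride ortho to the nitrile, a linear, non-enolisable activating group that stabilises the Meisenheimer adduct even when flanked by two ortho substituents; the carbinol C–O bond is not broken, so C2' keeps its endo oxygen and exo hydrogen.

Step 5
Reactants: 9 aryl ether nitrile; 10 isobutyllithium
Product: 12 1-(2-{[(1R,2R,4S)-3,3-dimethylbicyclo[2.2.1]heptan-2-yl]oxy}-4,6-dimethoxyphenyl)-3-methylbutan-1-one, via ketimine 11 (not isolated)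
Conditions: 10 (1.5 equiv), Et2O, −78 → 0 °C; then 2 M HCl, THF, 40 °C
Reagents that add atoms: water, O
Why: Organolithium addition to the nitrile stops at the N-lithio ketimine (no second addition, no alpha-hydrogen to remove), and acidic hydrolysis then gives the aryl isobutyl ketone under conditions too mild to ionise the secondary endo-norbornyl aryl ether.

Step 6
Reactants: 12 aryl isobutyl ketone; 13 triethyl phosphonoacetate
Product: 14 ethyl (2E)-3-(2-{[(1R,2R,4S)-3,3-dimethylbicyclo[2.2.1]heptan-2-yl]oxy}-4,6-dimethoxyphenyl)-5-methylhex-2-enoate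
Conditions: 13, NaH, DME, 0 °C → rt; then 12, reflux
Reagents that add atoms: none
Why: Horner–Wadsworth–Emmons olefination, in which the weakly basic phosphonate anion does not enolise the ketone and the ester should end up trans to the larger, twisted aryl group to give mainly the (E)-enoate; the minor (Z)-isomer is separated by chromatography.

Step 7
Reactants: 14 (E)-enoate
Product: 15 (2E)-3-(2-{[(1R,2R,4S)-3,3-dimethylbicyclo[2.2.1]heptan-2-yl]oxy}-4,6-dimethoxyphenyl)-5-methylhex-2-en-1-ol
Conditions: i-Bu2AlH (2.5 equiv), CH2Cl2, −78 → 0 °C; aq. potassium sodium tartrate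
Reagents that add atoms: none
Why: 1,2-Reduction of the conjugated ester by the aluminium hydride gives the allylic alcohol without change of alkene geometry or loss of the aryl ethers.

Step 8
Reactants: 15 (E)-allylic alcohol
Product: 16 (2E)-3-(2-{[(1R,2R,4S)-3,3-dimethylbicyclo[2.2.1]heptan-2-yl]oxy}-4,6-dimethoxyphenyl)-5-methylhex-2-enal
Conditions: MnO2, CH2Cl2, rt
Reagents that add atoms: none
Why: Chemoselective allylic alcohol oxidation on MnO2 under neutral conditions should give the enal with the (E) geometry retained.

Step 9
Reactants: 16 (E)-enal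
Product: 18 3-formyl-4-isobutyl-5,7-dimethoxy spirochroman (O1 endo and C3 exo on the norbornane; isobutyl cis to C3'; CHO trans to isobutyl), via zwitterion 17 (not isolated)
Conditions: BF3·OEt2 (30 mol%), CH2Cl2, 0 °C → rt
Reagents that add atoms: none
Why: Coordination of BF3 to the aldehyde turns C4 of the styrene, which the two ortho substituents hold perpendicular to the arene and so out of conjugation with it, into a hydride acceptor, and the exo C2'–H, five atoms away through O1, C8a and C4a, is delivered to C4 through a six-membered transition state to leave zwitterion 17, an aryloxocarbenium ion at C2' facing a boron enolate at C3. The enolate carbon C3 then adds to C2' and closes the pyran ring, the only new ring, in a 6-(enolexo)-endo-trig mode. The closest known reaction type is the Lewis-acid-catalysed 1,5-hydride shift/cyclisation of ortho-vinylaryl alkyl ethers to chromans, and for the acceptor the BF3-catalysed hydroalkylation of enals by ether alpha-C–H bonds. Spiro C2 is controlled by the norbornane, since the exo C–H is the stereoelectronically better donor and C3, already held on that face, bonds exo as well, so O1 stays endo; C4 is fixed in the hydride transfer, where the flat C3–H arm of the alkene should lie on the side of the gem-dimethyl carbon C3' and the isobutyl arm beside bridgehead C1'–H, which after closure leaves isobutyl cis to C3'; C3 is enolisable, should settle with CHO trans to isobutyl, and is deleted in step 10. The step needs chemoselectivity between the two ether C–H donors that are 1,5 to C4, secured because a tertiary alpha-oxy C–H is a far better hydride donor than the C5 methoxy C–H, and it needs face selectivity at C4, which rests only on the size difference between C1'–H and the C3' gem-dimethyl group.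

Step 10
Reactants: 18 3-formyl spirochroman
Product: 19 (1R,2R,4S,4'S)-4'-isobutyl-5',7'-dimethoxy-3,3-dimethylspiro[bicyclo[2.2.1]heptane-2,2'-chromane]
Conditions: [Rh(cod)Cl]2 (5 mol%), dppp (12 mol%), diglyme, 160 °C, N2 stream
Reagents that add atoms: none
Why: Rhodium-catalysed aldehyde decarbonylation (oxidative addition into the formyl C–H bond, CO extrusion, C–H reductive elimination) converts C3–CHO into C3–H2 under neutral conditions that avoid base-induced retro-oxa-Michael opening of the beta-aryloxy aldehyde; the C3 stereocentre disappears and C2 and C4 are not touched.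

Step 11
Reactants: 19 dimethoxy spirochroman
Product: 21 (1R,2R,4S,4'S)-4'-isobutyl-5',7'-dimethoxy-3,3-dimethylspiro[bicyclo[2.2.1]heptane-2,2'-chromane]-6',8'-dicarbaldehyde, via 8-monoaldehyde 20 (not isolated)
Conditions: Cl2CHOMe (6 equiv), TiCl4 (6 equiv), CH2Cl2, −20 °C → rt; then ice/H2O
Reagents that add atoms: dichloromethyl methyl ether, COC(Cl)Cl; water, O
Why: Rieche formylation (Friedel–Crafts reaction with the chloromethoxycarbenium ion) at C8 and then C6, the only free positions of the ring and each ortho/para to all three oxygen donors, with excess reagent driving the slower second formylation; any methyl ether lost ortho to a new formyl group converges in step 12.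

Step 12
Reactants: 21 dialdehyde dimethyl ether
Product: 23 (1R,2R,4S,4'S)-5',7'-dihydroxy-4'-isobutyl-3,3-dimethylspiro[bicyclo[2.2.1]heptane-2,2'-chromane]-6',8'-dicarbaldehyde (CNP0150011.1), via 7-monophenol 22 (not isolated)
Conditions: NaSEt (8 equiv), DMF, 110 °C; then 1 M HCl
Reagents that add atoms: none
Why: SN2 O-demethylation by thiolate, which should be fast because each methoxy group is ortho to a formyl group and leaves as a vinylogous carboxylate, whereas the tertiary spiro ether cannot react by SN2 and, with no Lewis acid present, should not ionise, so C2 and C4 are preserved.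

## Compound list

1 | (1S,4R)-(−)-camphene | C=C2[C@@H]1CC[C@@H](C1)C2(C)C | starting material
2 | camphene ozonide (spiro-1,2,4-trioxolane; mixture at the trioxolane spiro carbon; not isolated) | C1OOC2(O1)[C@@H]3CC[C@@H](C3)C2(C)C | intermediate
3 | (1R,4S)-camphenilone, 3,3-dimethylbicyclo[2.2.1]heptan-2-one | O=C2[C@@H]1CC[C@@H](C1)C2(C)C | intermediate
4 | endo-camphenilol, (1R,2R,4S)-3,3-dimethylbicyclo[2.2.1]heptan-2-ol | O[C@@H]2[C@@H]1CC[C@@H](C1)C2(C)C | intermediate
5 | 1-fluoro-3,5-dimethoxybenzene | COc1cc(F)cc(OC)c1 | starting material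
6 | N-(chlorosulfonyl)-2-fluoro-4,6-dimethoxybenzamide (not isolated) | O=C(NS(=O)(=O)Cl)c1c(F)cc(OC)cc1OC | intermediate
7 | 2-fluoro-4,6-dimethoxybenzonitrile | N#Cc1c(F)cc(OC)cc1OC | intermediate
8 | sodium alkoxide of 4 (not isolated) | [Na+].[O-][C@@H]2[C@@H]1CC[C@@H](C1)C2(C)C | intermediate
9 | 2-{[(1R,2R,4S)-3,3-dimethylbicyclo[2.2.1]heptan-2-yl]oxy}-4,6-dimethoxybenzonitrile (endo ether) | N#Cc1c(OC)cc(OC)cc1O[C@@H]2[C@@H]3CC[C@@H](C3)C2(C)C | intermediate
10 | isobutyllithium | [Li]CC(C)C | starting material
11 | N-unsubstituted ketimine of 12 (not isolated) | CC(C)CC(=N)c1c(OC)cc(OC)cc1O[C@@H]2[C@@H]3CC[C@@H](C3)C2(C)C | intermediate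
12 | 1-(2-{[(1R,2R,4S)-3,3-dimethylbicyclo[2.2.1]heptan-2-yl]oxy}-4,6-dimethoxyphenyl)-3-methylbutan-1-one | CC(C)CC(=O)c1c(OC)cc(OC)cc1O[C@@H]2[C@@H]3CC[C@@H](C3)C2(C)C | intermediate
13 | triethyl phosphonoacetate | CCOC(=O)CP(=O)(OCC)OCC | starting material
14 | ethyl (2E)-3-aryl-5-methylhex-2-enoate (aryl as in 12; aryl trans to ester) | CCOC(=O)/C=C(CC(C)C)/c1c(OC)cc(OC)cc1O[C@@H]2[C@@H]3CC[C@@H](C3)C2(C)C | intermediate
15 | (2E)-3-aryl-5-methylhex-2-en-1-ol (aryl as in 12) | OC/C=C(CC(C)C)/c1c(OC)cc(OC)cc1O[C@@H]2[C@@H]3CC[C@@H](C3)C2(C)C | intermediate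
16 | (2E)-3-aryl-5-methylhex-2-enal (aryl as in 12; key-step precursor) | O=C/C=C(CC(C)C)/c1c(OC)cc(OC)cc1O[C@@H]2[C@@H]3CC[C@@H](C3)C2(C)C | intermediate
17 | zwitterion: aryloxocarbenium ion at C2' and BF3-bound enolate at C3, C4 already S (not isolated) | CC(C)C[C@@H](C=CO[B-](F)(F)F)c1c(OC)cc(OC)cc1[O+]=C2[C@@H]3CC[C@@H](C3)C2(C)C | intermediate
18 | 3-formyl-4-isobutyl-5,7-dimethoxy spirochroman (O1 endo, C3 exo; isobutyl cis to C3'; CHO trans to isobutyl) | CC(C)C[C@H]1[C@H](C=O)[C@@]2(Oc3cc(OC)cc(OC)c31)[C@@H]1CC[C@@H](C1)C2(C)C | intermediate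
19 | (1R,2R,4S,4'S)-4'-isobutyl-5',7'-dimethoxy-3,3-dimethylspiro[bicyclo[2.2.1]heptane-2,2'-chromane] | CC(C)C[C@H]1C[C@@]2(Oc3cc(OC)cc(OC)c31)[C@@H]1CC[C@@H](C1)C2(C)C | intermediate
20 | 8'-carbaldehyde of 19 (main monoformylated isomer; not isolated) | CC(C)C[C@H]1C[C@@]2(Oc3c(C=O)c(OC)cc(OC)c31)[C@@H]1CC[C@@H](C1)C2(C)C | intermediate
21 | 6',8'-dicarbaldehyde of 19 (5',7'-dimethoxy) | CC(C)C[C@H]1C[C@@]2(Oc3c(C=O)c(OC)c(C=O)c(OC)c31)[C@@H]1CC[C@@H](C1)C2(C)C | intermediate
22 | 7'-hydroxy-5'-methoxy dialdehyde (not isolated) | CC(C)C[C@H]1C[C@@]2(Oc3c(C=O)c(O)c(C=O)c(OC)c31)[C@@H]1CC[C@@H](C1)C2(C)C | intermediate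
23 | (1R,2R,4S,4'S)-5',7'-dihydroxy-4'-isobutyl-3,3-dimethylspiro[bicyclo[2.2.1]heptane-2,2'-chromane]-6',8'-dicarbaldehyde | CC(C)C[C@H]1C[C@@]2(Oc3c(C=O)c(O)c(C=O)c(O)c31)[C@@H]1CC[C@@H](C1)C2(C)C | target

## Step count and risks

Total: 12 steps. Longest linear sequence: 11 steps (1, 2, 4–12, from camphene); the arene branch (3, 4–12) is 10 steps.

**Step 9 (key step).** Hydride transfer from an aryl ether to a singly activated, beta,beta-disubstituted acceptor may be slower than Lewis-acid cleavage of the secondary norbornyl ether or oligomerisation of the enal. Face selection at C4 may be low, and the beta-aryloxy aldehyde may reopen by retro-oxa-Michael elimination on long exposure. The fallback builds the same C2–C3 bond by polar chemistry; it sets out from camphenilone 3 and arene 5 and returns at chroman 19. Friedel–Crafts acetylation of 5 (AcCl, AlCl3, CH2Cl2, 0 °C) should give 1-(2-fluoro-4,6-dimethoxyphenyl)ethan-1-one F1. Its lithium enolate (LiN(i-Pr)2, THF, −78 °C) should add to the exo face of 3 to give the beta-hydroxy ketone F2 with the tertiary oxygen endo. KN(SiMe3)2 in THF/DMF should then close the pyran by intramolecular SNAr to the spiro chroman-4-one F3. Addition of i-BuMgBr/CeCl3 should give the tertiary benzylic alcohol F4. Ionic hydrogenation (Et3SiH, CF3CO2H, CH2Cl2, −20 °C) should deliver hydride to the benzylic cation from the face next to C1'–H, anti to the gem-dimethyl carbon, to give 19.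

**Step 6.** Addition of the phosphonate anion to a ketone flanked by two ortho alkoxy groups may be slow, and E/Z control may erode. The fallback sets out from ketone 12 and returns at enoate 14. LiC≡COEt (from ethoxyacetylene and n-BuLi, THF, −78 °C), a small and weakly basic nucleophile, should add to 12 to give the tertiary propargylic alcohol F5. Meyer–Schuster rearrangement (Sc(OTf)3 cat., EtOH, CH2Cl2, rt) should then give 14, favouring the (E)-isomer.

**Step 12.** The second demethylation may stall once the first phenoxide has formed and lowered the leaving-group ability at C5, or thiolate may attack the activated aryl carbon in place of the methyl group. The fallback reverses the order of the last two operations; it sets out from chroman 19 and returns at target 23. Ether cleavage with excess MeMgI (neat, 160 °C), which is known to spare 2,2-dialkylchroman ethers, should give the 5,7-dihydroxychroman F6. Vilsmeier–Haack diformylation (POCl3, DMF, then aqueous hydrolysis) at C6 and C8 of this phloroglucinol-type ring should then give 23.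

## Further compounds

F1 | step 9 | 1-(2-fluoro-4,6-dimethoxyphenyl)ethan-1-one | CC(=O)c1c(F)cc(OC)cc1OC
F2 | step 9 | 1-(2-fluoro-4,6-dimethoxyphenyl)-2-[(1R,2R,4S)-2-hydroxy-3,3-dimethylbicyclo[2.2.1]heptan-2-yl]ethan-1-one (OH endo, CH2 exo) | O=C(C[C@@]2(O)[C@@H]3CC[C@@H](C3)C2(C)C)c1c(F)cc(OC)cc1OC
F3 | step 9 | 5',7'-dimethoxy-3,3-dimethylspiro[bicyclo[2.2.1]heptane-2,2'-chroman]-4'-one (O1 endo) | O=C1C[C@@]2(Oc3cc(OC)cc(OC)c31)[C@@H]1CC[C@@H](C1)C2(C)C
F4 | step 9 | 4'-hydroxy-4'-isobutyl-5',7'-dimethoxy-3,3-dimethylspiro[bicyclo[2.2.1]heptane-2,2'-chromane] (mixture at C4') | CC(C)CC1(O)C[C@@]2(Oc3cc(OC)cc(OC)c31)[C@@H]1CC[C@@H](C1)C2(C)C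
F5 | step 6 | 1-ethoxy-3-aryl-5-methylhex-1-yn-3-ol (aryl as in 12; mixture at the carbinol carbon) | CCOC#CC(O)(CC(C)C)c1c(OC)cc(OC)cc1O[C@@H]2[C@@H]3CC[C@@H](C3)C2(C)C
F6 | step 12 | (1R,2R,4S,4'S)-4'-isobutyl-3,3-dimethylspiro[bicyclo[2.2.1]heptane-2,2'-chromane]-5',7'-diol | CC(C)C[C@H]1C[C@@]2(Oc3cc(O)cc(O)c31)[C@@H]1CC[C@@H](C1)C2(C)C
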